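I decided to plan the flask around one number, the target output u: the molarity of target made per minute, read from the runs as percent of target times the solid substrate charged, divided by the time.

| setting | violet | amber | blue | flask |
|---|---|---|---|---|
| solid substrate | 0.10 M | 0.16 M | 0.21 M | 0.21 M |
| gas phase | 15 mM (held) | 15 mM (held) | 15 mM (held) | 15 mM (held) |
| protic impurity | 0.021 M | 0.021 M | 0.011 M | 0.0210 M |
| remark | run made earlier | run made earlier | run made earlier |  |
| time |  |  |  | 8.0 min |

| run | time / min | target / % | solid substrate / % |
|---|---|---|---|
| violet | 0.417 | 7 | 43 |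
| violet | 0.667 | 6 | 24 |
| violet | 1.00 | 12 | 0 |
| violet | 2.00 | 25 | 1 |
| violet | 3.00 | 38 | 2 |
| violet | 5.00 | 47 | 3 |
| amber | 0.417 | 3 | 62 |
| amber | 0.667 | 3 | 52 |
| amber | 1.00 | 10 | 40 |
| amber | 2.00 | 20 | 9 |
| amber | 3.00 | 27 | 3 |
| amber | 5.00 | 43 | 0 |
| blue | 1.00 | 5 | 53 |
| blue | 2.00 | 17 | 31 |
| blue | 3.00 | 20 | 18 |
| blue | 4.00 | 27 | 2 |
| blue | 5.00 | 38 | 1 |

(each reading ± 2 percentage points)

- solid, in amounts per volume of the solution: solid substrate
- at the start none of the gas is dissolved
- the numbers in the tables scatter by 2 percentage points (one standard deviation)
- steps thought possible: gas phase <-> dissolved gas; starting material + dissolved gas -> target; dissolved gas + target -> over-reacted product; dissolved gas + protic impurity -> quenched reagent; target <-> isomer of the product; solid substrate <-> starting material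
- at the start none of the solid substrate is in solution

- how much target there is at 8.0 min, in percent of the solid substrate charged
- concentration of dissolved gas in solution at 8.0 min, in percent of saturation

I turned the settings one at a time, first by hand and then against the readings.

Solid substrate: if output ignores the charge, more solid lowers the percent, as y = u·t/c for target percent y at time t and charge c. At 3.00 min violet, amber and blue read 38 %, 27 % and 20 %, which is 0.0127 M min⁻¹, 0.0144 M min⁻¹ and 0.0140 M min⁻¹. This looked like a zero-order stretch, so I took their mean:

u = 0.0137 M min⁻¹

Protic impurity: by hand it could draw dissolved gas away from the path to target. But blue, with half of amber's impurity and also more solid substrate, read no higher output than amber at 3.00 min, so I left u unchanged.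

Time: by hand, the percent grows along a straight line. For the flask:

y = u·t/c = 52.1 %

But violet at 5.00 min read 47 % against a line of 68.4 %, so I expected the flask to come in below my figure.

The forecast gave 51 % target and dissolved gas at 27 % of saturation, holding the reaction “mainly limited by gas uptake”.

    gas phase ⇌ dissolved gas, rate k1*(csat - [dissolved gas]) (kL = 0.0627 s⁻¹)
    starting material + dissolved gas → target (k = 0.667 M⁻¹ s⁻¹)
    dissolved gas + target → over-reacted product (k = 0.190 M⁻¹ s⁻¹)
    dissolved gas + protic impurity → quenched reagent (k = 0.263 M⁻¹ s⁻¹)
    target ⇌ isomer of the product (K = 0.450, k = 0.0392 s⁻¹)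
    solid substrate ⇌ starting material, rate k6*(cs6 - [starting material]) while solid is left; crystals form when [starting material] > cs6 (solubility = 0.120 M, k = 0.0254 s⁻¹)

The flask gave 45.4 % target, with dissolved gas at 58.5 % of saturation. Over-reacted product stood at 18.0 % at 8.00 min. The mean output was 0.0119 M min⁻¹, below u, so my line stood 6.7 percentage points too high.

With 0.84 M of solid substrate at the same time, u gives 13.0 %. That neighbouring flask computed 13.7 %.

The runs were computed for substances that don't exist, noise included.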